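The data are simulated for an exercise.

What would the flask hold at 20 min, and in which hand?

all flasks: left-handed substrate 29 mM; right-handed substrate 29 mM

| flask | partner | precatalyst | remark | time |
|---|---|---|---|---|
| theta | 39 mM | 1.5 mM | run made earlier |  |
| alpha | 87 mM | 1.5 mM | run made earlier |  |
| zeta | 58 mM | 3 mM | run made earlier |  |
| flask | 58.0 mM | 1.5 mM |  | 20 min |

| run | time / min | left-handed product / % | right-handed product / % |
|---|---|---|---|
| theta | 2.00 | 7.8 | 1.7 |
| theta | 6.00 | 20.9 | 2.9 |
| theta | 10.0 | 28.0 | 3.7 |
| theta | 15.0 | 36.0 | 4.9 |
| alpha | 4.00 | 28.1 | 3.5 |
| alpha | 8.00 | 48.0 | 5.4 |
| alpha | 12.0 | 57.6 | 8.4 |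
| alpha | 15.0 | 62.9 | 8.0 |
| zeta | 4.00 | 23.1 | 2.2 |
| zeta | 8.00 | 35.7 | 2.8 |
| zeta | 12.0 | 45.4 | 3.2 |
| zeta | 15.0 | 49.1 | 5.8 |

(standard deviation of a reading: 1 percentage point)

* excess of left-handed product over right-handed product in the product at 1.0 min
* excess of left-handed product over right-handed product in the product at 20 min
* part of the left-handed substrate and right-handed substrate charged together that has reacted at 20 min

- partner is single-handed; left-handed substrate and right-handed substrate are mirror images of each other, charged as a racemate, each of them at the stated concentration
- the numbers in the tables scatter with a standard deviation of 1 percentage point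
- steps that have been proposed: partner + right-handed substrate -> right-handed product; partner + precatalyst -> racemization catalyst + spent reagent; partner + left-handed substrate -> left-handed product; 2 racemization catalyst <-> resting dimer; partner -> decomposition product; left-handed substrate + racemization catalyst <-> right-handed substrate + racemization catalyst
- an excess is below zero if the other one leads
- the handed part of partner does not stay in what it makes, so the products of the two hands are mirror images too

First I asked whether the two substrates could count as one pool. In the alpha run the left-handed product read 62.9% at 15.0 min, more than the half charged as left-handed substrate, so right-handed substrate had been turning into left-handed. I took the two hands as level.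

Next I asked how fast that pool falls. I defined the turnover constant as the pool's fractional loss per minute per mM of partner, the mean of the two hands' constants. With equal charges, the reciprocal of the fraction left, less 1, rises as this constant times charge times time. With unequal charges, the logarithm of partner's fraction left over the pool's rises as the constant times the charge difference times time. Zeta read 0.00140 /mM/min, alpha 0.00137 /mM/min and theta 0.00144 /mM/min. I carried their mean, 0.00140 /mM/min, as the turnover constant.

The flask charged partner and pool in the ratio 1.00, so I used the equal-charge rule: 38.1% left, 61.9% reacted. For the excess I pooled readings: 80.0% in the rows at 4.00 min, and 77.6% in the rows at 15.0 min.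

The forecast, for which “racemization is real”, gave 83%, 76% and 59%, which differ from my numbers.

The flask gave 80.4%, 79.2% and 61.8%.

    partner + right-handed substrate → right-handed product (k = 0.00460 /M/s)
    partner + precatalyst → racemization catalyst + spent reagent (k = 0.0200 /M/s)
    partner + left-handed substrate → left-handed product (k = 0.0450 /M/s)
    2 racemization catalyst ⇌ resting dimer, settled at all times (K = 3300 /M)
    partner → decomposition product (k = 7.50 × 10⁻⁷ /s)
    left-handed substrate + racemization catalyst ⇌ right-handed substrate + racemization catalyst, rate k6*[racemization catalyst]*[left-handed substrate] forward; the back reaction follows from the equilibrium constant (k = 32.0 /M/s)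

In the flask, partner consumed the substrates while it also turned precatalyst into racemization catalyst, which stood at 7.09% of the catalyst charged after 2.00 min and 19.2% after 20.0 min. The excess of right-handed substrate was 9.04% at 5.00 min and 4.78% at 10.0 min, and the relaxation half-life of the two substrates by the racemization step alone at the asked time, 0.626 min, was shorter than the run. My constant gave 55.1% left at 10.0 min; the flask held 55.5%.

In a neighbour flask with 14 mM of partner as limiting reagent, the unequal-charge rule gave 18.4% reacted. The computed value was 18.5%.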